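**Plan**

- Numbering (eudesmane): ring A = C1–C5 + C10 (C1 senecioate, C2 acetate, C3=C4–CH3); ring B = C5–C10 (C7 isopropenyl, C9 acetate); C10 is the quaternary ring-fusion carbon carrying C14 (CH2OH); C5 is the ring-fusion CH.
- Retrosynthesis: after the esters, cut C7–C11 (isopropenyl cuprate on a C7=C8 enone), then C3=C4 (RCM). The array O–C9–C10(quaternary)–C14–O, with ring carbon C5 on C10, is the product pattern of a 2,3-epoxy alcohol semipinacol shift; the C5–C10 bond is therefore traced back to a C5–C9 bond, i.e. ring B to the cyclopentane C5–C6–C7–C8–C9 carrying a C10–C14 epoxide on C9. The last cut is C9–C10 (vinylcerium + 2-isopropenylcyclopentanone).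
- Forward: the two fragments are joined at C9–C10, the C10=C14 alkene is epoxidised, ring B arises by ring expansion (5 → 6) with formation of quaternary C10, ring A is closed by RCM, then C7 and C9 are functionalised and the ester pattern is set.
- Stereochemistry: C1/C2 from D-erythronolactone; C5 from a lipase-resolved trans-2-isopropenylcyclopentanol; C10 from the face of the directed epoxidation (C9–OH and the C1 centre matched), then inversion at C10 and retention at C5 in the shift (trans ring fusion); C7 by axial cuprate attack anti to C4; C9 by hydride attack anti to the axial isopropenyl group.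

Key step: step 11

Remark: commercial (−)-2,3-O-isopropylidene-D-erythronolactone is taken to be the (3aR,6aR) enantiomer, which maps onto C1 (R) and C2 (S) of the target.

**Route**

Step 1
Reactants: 1 (−)-2,3-O-isopropylidene-D-erythronolactone
Product: 2 2,3-O-isopropylidene-D-erythrose (lactol; anomer mixture)
Conditions: iBu2AlH, CH2Cl2, −78 °C; aq. Rochelle salt
Reagents that add atoms: none
Why: Partial reduction of a lactone with iBu2AlH at low temperature should stop at the aluminium hemiacetal and give the lactol on work-up, with no stereocentre touched.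

Step 2
Reactants: 2 2,3-O-isopropylidene-D-erythrose
Product: 3 [(4R,5S)-2,2-dimethyl-5-vinyl-1,3-dioxolan-4-yl]methanol
Conditions: Ph3PCH3Br, KOtBu, THF, 0 °C → reflux
Reagents that add atoms: methyltriphenylphosphonium bromide, C[P+](c1ccccc1)(c1ccccc1)c1ccccc1.[Br-]
Why: Wittig methylenation of the open aldehyde form of the lactol should give the vinyl dioxolane with the cis-acetonide centres (future C1 and C2) unchanged.

Step 3
Reactants: 3 [(4R,5S)-2,2-dimethyl-5-vinyl-1,3-dioxolan-4-yl]methanol
Product: 4 (4S,5S)-2,2-dimethyl-5-vinyl-1,3-dioxolane-4-carbaldehyde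
Conditions: Dess–Martin periodinane, CH2Cl2, 0 °C → rt; used crude
Reagents that add atoms: none
Why: Dess–Martin oxidation of the primary alcohol under non-basic conditions should give the aldehyde without epimerising the α-alkoxy centre.

Step 4
Reactants: 4 (4S,5S)-2,2-dimethyl-5-vinyl-1,3-dioxolane-4-carbaldehyde
Product: 5 (4R,5S)-4-ethynyl-2,2-dimethyl-5-vinyl-1,3-dioxolane
Conditions: dimethyl (1-diazo-2-oxopropyl)phosphonate, K2CO3, MeOH, 0 °C → rt
Reagents that add atoms: dimethyl (1-diazo-2-oxopropyl)phosphonate, COP(=O)(OC)C(=[N+]=[N-])C(C)=O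
Why: Ohira–Bestmann (Seyferth–Gilbert) homologation should turn the aldehyde into the terminal alkyne (future C10 and C14); it is run cold so that the cis-acetonide does not epimerise.

Step 5
Reactants: 5 (4R,5S)-4-ethynyl-2,2-dimethyl-5-vinyl-1,3-dioxolane
Product: 6 tributyl{1-[(4S,5S)-2,2-dimethyl-5-vinyl-1,3-dioxolan-4-yl]vinyl}stannane
Conditions: Bu3SnH, Mo(CO)3(CNtBu)3 (cat.; from Mo(CO)6 and t-BuNC), hydroquinone (cat.), THF, 55 °C
Reagents that add atoms: tributyltin hydride, CCCC[SnH](CCCC)CCCC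
Why: Molybdenum-catalysed hydrostannation places tin on the internal carbon of terminal propargylic ethers and acetals, so the 1,1-disubstituted vinylstannane (tin on future C10) should form.

Step 6
Reactants: 7 cyclopentene oxide
Product: 8 rac-trans-2-(prop-1-en-2-yl)cyclopentan-1-ol
Conditions: isopropenylmagnesium bromide, CuI (cat.), THF, −30 → 0 °C; aq. NH4Cl
Reagents that add atoms: isopropenylmagnesium bromide, C=C(C)[Mg]Br
Why: Copper-catalysed SN2 opening of the meso epoxide by the Grignard reagent proceeds with inversion and should give the trans alcohol as the racemate.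

Step 7
Reactants: 8 rac-trans-2-(prop-1-en-2-yl)cyclopentan-1-ol
Product: 9 (1S,2R)-2-(prop-1-en-2-yl)cyclopentan-1-ol
Conditions: Amano lipase PS (Burkholderia cepacia), vinyl acetate, MTBE, 30 °C, stopped beyond half conversion; chromatography
Reagents that add atoms: none
Why: Lipase-catalysed kinetic resolution by transesterification should acylate the (1R,2S)-enantiomer, in line with the usual lipase preference for secondary alcohols, and leave the (1S,2R)-alcohol that carries the future C5 configuration.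

Step 8
Reactants: 9 (1S,2R)-2-(prop-1-en-2-yl)cyclopentan-1-ol
Product: 10 (R)-2-(prop-1-en-2-yl)cyclopentan-1-one
Conditions: Dess–Martin periodinane, CH2Cl2, 0 °C; used at once
Reagents that add atoms: none
Why: Dess–Martin oxidation under neutral conditions should keep both the α-stereocentre (future C5) and the β,γ-position of the double bond.

Step 9
Reactants: 6 tributyl{1-[(4S,5S)-2,2-dimethyl-5-vinyl-1,3-dioxolan-4-yl]vinyl}stannane; 10 (R)-2-(prop-1-en-2-yl)cyclopentan-1-one
Product: 13 (1R,2R)-1-{1-[(4R,5S)-2,2-dimethyl-5-vinyl-1,3-dioxolan-4-yl]vinyl}-2-(prop-1-en-2-yl)cyclopentan-1-ol (hydroxyl cis to isopropenyl), via vinyllithium 11 (not isolated), via vinylcerium dichloride 12 (not isolated)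
Conditions: n-BuLi, THF, −78 °C; anhydrous CeCl3, −78 °C; then 10, −78 °C; aq. NH4Cl
Reagents that add atoms: none
Why: Tin–lithium exchange, transmetalation to the weakly basic organocerium reagent and 1,2-addition to the enolisable ketone should form the C9–C10 bond from the face anti to the α-isopropenyl group, so that the new C9 hydroxyl is cis to it.

Step 10
Reactants: 13 tertiary allylic alcohol
Product: 14 (1R,2R)-1-{(2R)-2-[(4S,5S)-2,2-dimethyl-5-vinyl-1,3-dioxolan-4-yl]oxiran-2-yl}-2-(prop-1-en-2-yl)cyclopentan-1-ol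
Conditions: VO(acac)2 (cat.), t-BuOOH, CH2Cl2, 0 °C → rt
Reagents that add atoms: tert-butyl hydroperoxide, CC(C)(C)OO
Why: Hydroxyl-directed vanadium-catalysed epoxidation should touch only the allylic C10=C14 alkene and deliver oxygen from the face that lets the ring CH2 (C8), not the branched C5, eclipse the C10–C1 bond (A(1,2) strain); this face is also anti to C2 of the dioxolane, which gives the C10 configuration shown (erythro to the C1–O bond).

Step 11
Reactants: 14 epoxy alcohol
Product: 15 (2R,3R)-2-[(4R,5S)-2,2-dimethyl-5-vinyl-1,3-dioxolan-4-yl]-2-(hydroxymethyl)-3-(prop-1-en-2-yl)cyclohexan-1-one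
Conditions: BF3·OEt2, CH2Cl2, −78 → −40 °C; aq. NaHCO3
Reagents that add atoms: none
Why: BF3 binds the epoxide oxygen, the tertiary C10–O bond ionises and ring carbon C5 shifts from the carbinol carbon C9 to C10 antiperiplanar to the leaving oxygen while the C9 hydroxyl collapses to the ketone; this is a semipinacol rearrangement of a 2,3-epoxy tertiary alcohol, and the closest known type is the Lewis-acid rearrangement of 1-(oxiran-2-yl)cycloalkanols to 2-(hydroxymethyl)cycloalkanones. Ring B is not closed by a cyclisation but grows from the five-membered ring C5–C6–C7–C8–C9 to the six-membered ring C5–C10 by this 1,2-alkyl shift. The new quaternary centre C10 is formed with inversion at the epoxide carbon and is therefore controlled by the epoxide configuration from step 10, and C5 migrates with retention, which together fix C14 anti to H5 as needed for the trans ring fusion. The step needs migration of C5 in preference to C8 and to a hydride shift from C14: C5 is the more substituted, allylic carbon and so the better migrating group, the free tertiary hydroxyl gives a push that the ether oxygen at C1 cannot, and the low temperature should hold back olefin participation and acetal cleavage.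

Step 12
Reactants: 15 β-hydroxy ketone
Product: 16 (2R,3R)-2-{[tert-butyl(diphenyl)silyl]oxymethyl}-2-[(4R,5S)-2,2-dimethyl-5-vinyl-1,3-dioxolan-4-yl]-3-(prop-1-en-2-yl)cyclohexan-1-one
Conditions: TBDPSCl, imidazole, DMF, rt
Reagents that add atoms: tert-butyl(chloro)diphenylsilane, CC(C)(C)[Si](Cl)(c1ccccc1)c1ccccc1
Why: Silylation of the primary hydroxyl should protect C14–OH and remove the retro-aldol risk of the β-hydroxy ketone.

Step 13
Reactants: 16 silyl ether diene
Product: 17 14-[tert-butyl(diphenyl)silyl]oxy-1,2-O-isopropylidene-1,2-dihydroxy-11,12,13-trinoreudesm-3-en-9-one (trans-fused; C1, C2, C5 and C10 as in the target)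
Conditions: second-generation Grubbs catalyst (H2IMes)(PCy3)Cl2Ru=CHPh (cat.), CH2Cl2, 40 °C
Reagents that add atoms: none
Why: Ring-closing metathesis between the isopropenyl group on C5 and the vinyl group on C2 should close the six-membered ring A with the trisubstituted C3=C4 alkene, the trans fusion following from the C5 and C10 configurations.

Step 14
Reactants: 17 tricyclic ketone
Product: 19 14-[tert-butyl(diphenyl)silyl]oxy-1,2-O-isopropylidene-1,2-dihydroxy-11,12,13-trinoreudesma-3,7-dien-9-one, via trimethylsilyl enol ether 18 (not isolated)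
Conditions: LiN(iPr)2 (LDA), Me3SiCl, THF, −78 °C; then Pd(OAc)2, MeCN, rt
Reagents that add atoms: none
Why: Saegusa–Ito oxidation should give the C7=C8 enone regioselectively, because C8 is the only enolisable position of the ketone.

Step 15
Reactants: 19 enone
Product: 20 14-[tert-butyl(diphenyl)silyl]oxy-1,2-O-isopropylidene-1,2-dihydroxyeudesma-3,11-dien-9-one (C7 isopropenyl axial, cis to H5)
Conditions: isopropenylmagnesium bromide, CuBr·SMe2 (cat.), THF, −40 °C; aq. NH4Cl
Reagents that add atoms: isopropenylmagnesium bromide, C=C(C)[Mg]Br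
Why: Copper-catalysed conjugate addition by axial attack on the cyclohexenone, anti to the C5–C4 bond (the 3,5-trans rule), should place the isopropenyl group axial at C7, cis to H5 and anti to C14.

Step 16
Reactants: 20 ketone
Product: 21 14-[tert-butyl(diphenyl)silyl]oxy-1,2-O-isopropylidene-eudesma-3,11-diene-1,2,9-triol (C9 hydroxyl axial, cis to the isopropenyl group, anti to C14)
Conditions: LiBH(s-Bu)3 (L-Selectride), THF, −78 → 0 °C; H2O
Reagents that add atoms: none
Why: Reduction with a bulky borohydride should occur from the equatorial direction, because the axial trajectory is blocked by the syn-axial isopropenyl group at C7, and so give the axial C9 alcohol.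

Step 17
Reactants: 21 acetonide alcohol
Product: 22 14-[tert-butyl(diphenyl)silyl]oxyeudesma-3,11-diene-1,2,9-triol
Conditions: AcOH/H2O 4:1, 55 °C
Reagents that add atoms: none
Why: Acid hydrolysis of the acetonide should free the cis-1,2-diol while the TBDPS ether and the alkenes survive aqueous acetic acid.

Step 18
Reactants: 22 triol
Product: 24 14-[tert-butyl(diphenyl)silyl]oxy-2,9-dihydroxyeudesma-3,11-dien-1-yl 3-methylbut-2-enoate, via dibutylstannylene acetal 23 (not isolated)
Conditions: Bu2SnO, toluene, reflux (−H2O); then 3-methylbut-2-enoyl chloride, 0 °C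
Reagents that add atoms: 3-methylbut-2-enoyl chloride, CC(C)=CC(=O)Cl
Why: Acylation through the dibutylstannylene acetal of a cis-diol activates the equatorial oxygen, so the senecioate should go to O1 rather than to the pseudoaxial allylic O2, and the hindered axial C9 hydroxyl should not react.

Step 19
Reactants: 24 senecioate diol
Product: 25 2,9-diacetoxy-14-[tert-butyl(diphenyl)silyl]oxyeudesma-3,11-dien-1-yl 3-methylbut-2-enoate
Conditions: Ac2O, DMAP, pyridine, 40 °C
Reagents that add atoms: acetic anhydride, CC(=O)OC(C)=O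
Why: DMAP-catalysed acetylation should esterify the two remaining secondary hydroxyls at C2 and C9.

Step 20
Reactants: 25 silyl ether
Product: 26 target, (1R,2S,5R,7S,9S,10S)-2,9-diacetoxy-14-hydroxyeudesma-3,11-dien-1-yl 3-methylbut-2-enoate
Conditions: HF·pyridine, THF/pyridine, 0 °C → rt
Reagents that add atoms: none
Why: Fluoride cleavage of the silyl ether under acidic conditions should free C14–OH without 1,3-acyl migration from O1 or O9.

**Compound list**

1 | (−)-2,3-O-isopropylidene-D-erythronolactone, (3aR,6aR) | O=C1OC[C@H]2OC(C)(C)O[C@@H]12 | starting material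
2 | 2,3-O-isopropylidene-D-erythrose (lactol; anomer mixture) | OC1OC[C@H]2OC(C)(C)O[C@@H]12 | intermediate
3 | [(4R,5S)-2,2-dimethyl-5-vinyl-1,3-dioxolan-4-yl]methanol | OC[C@H]1OC(C)(C)O[C@H]1C=C | intermediate
4 | (4S,5S)-2,2-dimethyl-5-vinyl-1,3-dioxolane-4-carbaldehyde | O=C[C@H]1OC(C)(C)O[C@H]1C=C | intermediate
5 | (4R,5S)-4-ethynyl-2,2-dimethyl-5-vinyl-1,3-dioxolane | C#C[C@H]1OC(C)(C)O[C@H]1C=C | intermediate
6 | tributyl{1-[(4S,5S)-2,2-dimethyl-5-vinyl-1,3-dioxolan-4-yl]vinyl}stannane | C=C([Sn](CCCC)(CCCC)CCCC)[C@H]1OC(C)(C)O[C@H]1C=C | intermediate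
7 | cyclopentene oxide | C1CC2OC2C1 | starting material
8 | rac-trans-2-(prop-1-en-2-yl)cyclopentan-1-ol (both enantiomers) | O[C@H]1CCC[C@@H]1C(C)=C.O[C@@H]1CCC[C@H]1C(C)=C | intermediate
9 | (1S,2R)-2-(prop-1-en-2-yl)cyclopentan-1-ol | O[C@H]1CCC[C@@H]1C(C)=C | intermediate
10 | (R)-2-(prop-1-en-2-yl)cyclopentan-1-one | C=C(C)[C@H]1CCCC1=O | intermediate
11 | vinyllithium from 6 (Li in place of SnBu3) | [Li]C(=C)[C@H]1OC(C)(C)O[C@H]1C=C | intermediate
12 | vinylcerium dichloride from 11 | Cl[Ce](Cl)C(=C)[C@H]1OC(C)(C)O[C@H]1C=C | intermediate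
13 | (1R,2R)-1-{1-[(4R,5S)-2,2-dimethyl-5-vinyl-1,3-dioxolan-4-yl]vinyl}-2-(prop-1-en-2-yl)cyclopentan-1-ol | C=C(C)[C@H]1CCC[C@]1(O)C(=C)[C@H]2OC(C)(C)O[C@H]2C=C | intermediate
14 | (1R,2R)-1-{(2R)-2-[(4S,5S)-2,2-dimethyl-5-vinyl-1,3-dioxolan-4-yl]oxiran-2-yl}-2-(prop-1-en-2-yl)cyclopentan-1-ol | C=C(C)[C@H]1CCC[C@]1(O)[C@@]2(CO2)[C@H]3OC(C)(C)O[C@H]3C=C | intermediate
15 | (2R,3R)-2-[(4R,5S)-2,2-dimethyl-5-vinyl-1,3-dioxolan-4-yl]-2-(hydroxymethyl)-3-(prop-1-en-2-yl)cyclohexan-1-one | C1CC(=O)[C@@]([C@H]2OC(C)(C)O[C@H]2C=C)(CO)[C@H](C1)C(C)=C | intermediate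
16 | TBDPS ether of 15 | C1CC(=O)[C@@]([C@H]2OC(C)(C)O[C@H]2C=C)(CO[Si](c2ccccc2)(c2ccccc2)C(C)(C)C)[C@H](C1)C(C)=C | intermediate
17 | 14-TBDPS-oxy-1,2-O-isopropylidene-1,2-dihydroxy-11,12,13-trinoreudesm-3-en-9-one (trans-fused) | C1CC(=O)[C@@]2(CO[Si](c3ccccc3)(c3ccccc3)C(C)(C)C)[C@H](C1)C(C)=C[C@@H]3OC(C)(C)O[C@H]23 | intermediate
18 | C8=C9 trimethylsilyl enol ether of 17 | C1C=C(O[Si](C)(C)C)[C@@]2(CO[Si](c3ccccc3)(c3ccccc3)C(C)(C)C)[C@H](C1)C(C)=C[C@@H]3OC(C)(C)O[C@H]23 | intermediate
19 | 14-TBDPS-oxy-1,2-O-isopropylidene-1,2-dihydroxy-11,12,13-trinoreudesma-3,7-dien-9-one | C1=CC(=O)[C@@]2(CO[Si](c3ccccc3)(c3ccccc3)C(C)(C)C)[C@H](C1)C(C)=C[C@@H]3OC(C)(C)O[C@H]23 | intermediate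
20 | 14-TBDPS-oxy-1,2-O-isopropylidene-1,2-dihydroxyeudesma-3,11-dien-9-one (C7 isopropenyl cis to H5) | C=C(C)[C@@H]1CC(=O)[C@@]2(CO[Si](c3ccccc3)(c3ccccc3)C(C)(C)C)[C@H](C1)C(C)=C[C@@H]3OC(C)(C)O[C@H]23 | intermediate
21 | 14-TBDPS-oxy-1,2-O-isopropylidene-eudesma-3,11-diene-1,2,9-triol (C9–OH anti to C14) | C=C(C)[C@@H]1C[C@H](O)[C@@]2(CO[Si](c3ccccc3)(c3ccccc3)C(C)(C)C)[C@H](C1)C(C)=C[C@@H]3OC(C)(C)O[C@H]23 | intermediate
22 | 14-TBDPS-oxyeudesma-3,11-diene-1,2,9-triol | C=C(C)[C@@H]1C[C@H](O)[C@@]2(CO[Si](c3ccccc3)(c3ccccc3)C(C)(C)C)[C@H](C1)C(C)=C[C@H](O)[C@@H]2O | intermediate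
23 | 1,2-O-dibutylstannylene acetal of 22 | C=C(C)[C@@H]1C[C@H](O)[C@@]2(CO[Si](c3ccccc3)(c3ccccc3)C(C)(C)C)[C@H](C1)C(C)=C[C@@H]3O[Sn](CCCC)(CCCC)O[C@H]23 | intermediate
24 | 14-TBDPS-oxy-2,9-dihydroxyeudesma-3,11-dien-1-yl 3-methylbut-2-enoate | C=C(C)[C@@H]1C[C@H](O)[C@@]2(CO[Si](c3ccccc3)(c3ccccc3)C(C)(C)C)[C@H](C1)C(C)=C[C@H](O)[C@@H]2OC(=O)C=C(C)C | intermediate
25 | 2,9-diacetoxy-14-TBDPS-oxyeudesma-3,11-dien-1-yl 3-methylbut-2-enoate | C=C(C)[C@@H]1C[C@H](OC(C)=O)[C@@]2(CO[Si](c3ccccc3)(c3ccccc3)C(C)(C)C)[C@H](C1)C(C)=C[C@H](OC(C)=O)[C@@H]2OC(=O)C=C(C)C | intermediate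
26 | (1R,2S,5R,7S,9S,10S)-2,9-diacetoxy-14-hydroxyeudesma-3,11-dien-1-yl 3-methylbut-2-enoate (CNP0320218.1) | C=C(C)[C@@H]1C[C@H](OC(C)=O)[C@@]2(CO)[C@H](C1)C(C)=C[C@H](OC(C)=O)[C@@H]2OC(=O)C=C(C)C | target

**Step count and risks**

Total step count: 20 (steps 1–5 to stannane 6, steps 6–8 to ketone 10, steps 9–20 after the union).
Longest linear sequence: 17 steps (steps 1–5, then 9–20).

Steps most likely to fail:

1. Step 11 (ring expansion). What may go wrong: migration of the unsubstituted ring carbon C8 or a hydride shift from C14 in place of the C5 shift, or opening of the activated epoxide by the acetonide oxygen or the isopropenyl π bond. The fallback takes the C5 substituent out of the rearrangement, so that both ring carbons are equivalent, and brings it in afterwards; it also avoids the α-stereogenic ketone 10. It sets out from stannane 6. The vinylcerium reagent 12, made as in step 9, is added to cyclopentanone to give the tertiary alcohol 1-{1-[(4R,5S)-2,2-dimethyl-5-vinyl-1,3-dioxolan-4-yl]vinyl}cyclopentan-1-ol F1. VO(acac)2/t-BuOOH epoxidation, now controlled by the dioxolane centre alone, should give the epoxy alcohol F2. BF3·OEt2 should then give, by the same semipinacol shift without a regiochemical choice, the 2-(hydroxymethyl)cyclohexanone F3, which is silylated (TBDPSCl, imidazole) to the silyl ether F4. Double dehydrogenation with IBX (DMSO, 80 °C) should give the 6,6-disubstituted cyclohexa-2,4-dienone F5. Copper-catalysed 1,6-addition of isopropenylmagnesium bromide at C5, anti to the branched dioxolanyl group, should give the β,γ-enone F6, and DBU should move the double bond into conjugation to give the enone F7. Ring-closing metathesis as in step 13 then closes ring A and the route is rejoined at enone 19.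

2. Step 16 (C9 reduction). What may go wrong: poor facial selectivity, because the equatorial trajectory is itself hindered by the axial CH2OSi group on C10, or silyl migration from O14 to the new C9 alkoxide. The fallback replaces steric control by intramolecular hydride delivery. It sets out from ketone 20: HF·pyridine removes the silyl group to give the β-hydroxy ketone F8; Me4NBH(OAc)3 in MeCN/AcOH at −20 °C (Evans–Saksena reduction) delivers hydride from the boron bound to O14, i.e. from the C14 face, and should give the anti-1,3-diol F9; selective silylation of the primary hydroxyl (TBDPSCl, imidazole) returns to the route at 21.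

3. Step 18 (regioselective senecioylation). What may go wrong: acylation at O2 instead of O1, or acyl migration between the cis-oxygens, because O1 lies next to the quaternary C10. The fallback fixes the acetate on O2 first by stereoelectronic orthoester opening. It sets out from triol 22: trimethyl orthoacetate with catalytic camphorsulfonic acid gives the cyclic 1,2-orthoacetate F10; mild aqueous acetic acid should open it to the axial C2 acetate with free equatorial C1 hydroxyl F11; 3-methylbut-2-enoyl chloride with DMAP should acylate O1 faster than the hindered axial O9 and give the senecioate F12; acetylation of the C9 hydroxyl (Ac2O, DMAP) returns to the route at 25.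

**Further compounds**

F1 | step 11 | 1-{1-[(4R,5S)-2,2-dimethyl-5-vinyl-1,3-dioxolan-4-yl]vinyl}cyclopentan-1-ol | OC1(CCCC1)C(=C)[C@H]2OC(C)(C)O[C@H]2C=C
F2 | step 11 | 1-{2-[2,2-dimethyl-5-vinyl-1,3-dioxolan-4-yl]oxiran-2-yl}cyclopentan-1-ol (C10 as in 14) | OC1(CCCC1)[C@@]2(CO2)[C@H]3OC(C)(C)O[C@H]3C=C
F3 | step 11 | 2-[2,2-dimethyl-5-vinyl-1,3-dioxolan-4-yl]-2-(hydroxymethyl)cyclohexan-1-one (C10 as in 15) | C1CC(=O)[C@@]([C@H]2OC(C)(C)O[C@H]2C=C)(CO)CC1
F4 | step 11 | TBDPS ether of F3 | C1CC(=O)[C@@]([C@H]2OC(C)(C)O[C@H]2C=C)(CO[Si](c2ccccc2)(c2ccccc2)C(C)(C)C)CC1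
F5 | step 11 | 6-(TBDPS-oxymethyl)-6-[2,2-dimethyl-5-vinyl-1,3-dioxolan-4-yl]cyclohexa-2,4-dien-1-one | C1=CC(=O)[C@@]([C@H]2OC(C)(C)O[C@H]2C=C)(CO[Si](c2ccccc2)(c2ccccc2)C(C)(C)C)C=C1
F6 | step 11 | β,γ-enone from 1,6-addition (C5 isopropenyl, C6=C7) | C1=C[C@H](C(C)=C)[C@]([C@H]2OC(C)(C)O[C@H]2C=C)(CO[Si](c2ccccc2)(c2ccccc2)C(C)(C)C)C(=O)C1
F7 | step 11 | conjugated enone (C5 isopropenyl, C7=C8), the 7,8-didehydro form of 16 | C1=CC(=O)[C@@]([C@H]2OC(C)(C)O[C@H]2C=C)(CO[Si](c2ccccc2)(c2ccccc2)C(C)(C)C)[C@H](C1)C(C)=C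
F8 | step 16 | 14-hydroxy-1,2-O-isopropylidene-1,2-dihydroxyeudesma-3,11-dien-9-one | C=C(C)[C@@H]1CC(=O)[C@@]2(CO)[C@H](C1)C(C)=C[C@@H]3OC(C)(C)O[C@H]23
F9 | step 16 | 1,2-O-isopropylidene-eudesma-3,11-diene-1,2,9,14-tetrol (C9–OH anti to C14) | C=C(C)[C@@H]1C[C@H](O)[C@@]2(CO)[C@H](C1)C(C)=C[C@@H]3OC(C)(C)O[C@H]23
F10 | step 18 | cyclic 1,2-(methyl orthoacetate) of 22 | C=C(C)[C@@H]1C[C@H](O)[C@@]2(CO[Si](c3ccccc3)(c3ccccc3)C(C)(C)C)[C@H](C1)C(C)=C[C@@H]3OC(C)(OC)O[C@H]23
F11 | step 18 | 2-O-acetate of 22 (O1 and O9 free) | C=C(C)[C@@H]1C[C@H](O)[C@@]2(CO[Si](c3ccccc3)(c3ccccc3)C(C)(C)C)[C@H](C1)C(C)=C[C@H](OC(C)=O)[C@@H]2O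
F12 | step 18 | 2-acetoxy-9-hydroxy-14-TBDPS-oxyeudesma-3,11-dien-1-yl 3-methylbut-2-enoate | C=C(C)[C@@H]1C[C@H](O)[C@@]2(CO[Si](c3ccccc3)(c3ccccc3)C(C)(C)C)[C@H](C1)C(C)=C[C@H](OC(C)=O)[C@@H]2OC(=O)C=C(C)C
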